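**Strategy.** Ring A (C1–C5, C10) is disconnected at C3–C4, exploiting its quaternary gem-dimethyl carbon C4 beside the unfunctionalised methylene C3: C4 is recognised as the isopropenyl carbon of (R)-carvone, which also supplies all of ring B and C17. The key step is an iron-hydride hydrogen-atom-transfer cyclization in which the tertiary C4 radical closes 6-exo onto a tosylhydrazone carbon (C3); loss of sulfinate and N2 leaves a bare CH2, so ring A and its quaternary centre arise tracelessly with the trans ring fusion preset. The precursor is a monocyclic carvone-derived cyclohexenone carrying isopropenyl at C5 and a trans 3-carbon hydrazone chain on quaternary C10. The lactone ring is carried intact from bromobutyrolactone.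

Key step: step 5

Remark: labdane numbering is used for all intermediates (ring A = C1–C5 and C10, ring B = C5–C10, side chain C11–C16, C17 = exocyclic methylene carbon, C20 = angular methyl); the sulfur-bearing carbon C13 of 23–26 is a mixture of epimers that converges in step 14.

**Step 1**
Reactants: 1 (R)-(−)-carvone
Product: 3 (5R)-2,6-dimethyl-5-(prop-1-en-2-yl)cyclohex-2-en-1-one (6-methylcarvone; both C6 epimers), via lithium dienolate 2 (not isolated)
Conditions: LiN(i-Pr)2, THF, −78 °C; MeI, −78 → 0 °C
Reagents that add atoms: iodomethane, CI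
Why: Kinetic α′-deprotonation of the enone gives the cross-conjugated lithium enolate, which is C-methylated (enolate alkylation); the configuration of the new centre (future C10) is irrelevant because it is re-enolized in step 2.

**Step 2**
Reactants: 3 6-methylcarvone
Product: 5 (5S,6S)-2,6-dimethyl-5-(prop-1-en-2-yl)-6-(prop-2-yn-1-yl)cyclohex-2-en-1-one (propargyl trans to isopropenyl), via lithium enolate 4 (not isolated)
Conditions: LiN(i-Pr)2, THF, −78 °C; DMPU, propargyl bromide, −78 → −20 °C
Reagents that add atoms: propargyl bromide, C#CCBr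
Why: Enolate alkylation of the tetrasubstituted enolate: the electrophile enters anti to the neighbouring isopropenyl group, so the C1–C3 chain is trans to isopropenyl and the C20 methyl cis, which fixes C10 relative to the carvone-derived C5 and presets the trans ring fusion.

**Step 3**
Reactants: 5 propargyl ketone
Product: 7 3-[(1S,6S)-1,3-dimethyl-2-oxo-6-(prop-1-en-2-yl)cyclohex-3-en-1-yl]propanal, via alkenylborane 6 (not isolated)
Conditions: Sia2BH (from BH3·SMe2 and 2-methylbut-2-ene), THF, 0 °C; then H2O2, pH 8 phosphate buffer, 0 → 20 °C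
Reagents that add atoms: hydrogen peroxide, OO
Why: Anti-Markovnikov hydroboration–oxidation of the terminal alkyne: the bulky dialkylborane adds to the alkyne far faster than to the hindered 1,1-disubstituted alkene or the enone, and buffered oxidation of the alkenylborane releases the aldehyde (C3) without epoxidizing the enone.

**Step 4**
Reactants: 7 keto aldehyde
Product: 8 N′-tosylhydrazone of aldehyde 7
Conditions: TsNHNH2, MeOH, 20 °C
Reagents that add atoms: 4-methylbenzenesulfonohydrazide, Cc1ccc(cc1)S(=O)(=O)NN
Why: Condensation of the sulfonyl hydrazide with the unhindered aldehyde is much faster than with the doubly α-branched conjugated ketone, giving the aldehyde tosylhydrazone chemoselectively.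

**Step 5**
Reactants: 8 tosylhydrazone
Product: 10 (4aS,8aS)-2,5,5,8a-tetramethyl-4a,5,6,7,8,8a-hexahydronaphthalen-1(4H)-one, via N-alkyl-N′-tosylhydrazide 9 (not isolated)
Conditions: Fe(acac)3, PhSiH3, EtOH–THF (0.02 M), 25 °C; then NaOAc, EtOH, 78 °C
Reagents that add atoms: none
Why: An iron hydride formed from Fe(acac)3 and PhSiH3 transfers a hydrogen atom to the terminal carbon of the isopropenyl group (Mukaiyama-type hydrogen atom transfer), the tertiary C4 radical adds to the hydrazone carbon C3 and the hydrazinyl radical is reduced to hydrazide 9; base-induced loss of sulfinate then gives the alkyldiazene, which expels N2 and leaves C3 as CH2, as in the Caglioti reduction of tosylhydrazones. The closest known reaction types are the hydrogen-atom-transfer coupling of olefins with sulfonylhydrazones (reductive alkylation, hydromethylation) and its intramolecular variant on alkene-tethered hydrazones. Ring A is closed in the 6-exo-trig mode onto the C=N bond through a chair-like transition state. No lasting stereocentre is created (C4 bears two methyl groups and the C3 centre of 9 is erased on loss of N2); the trans ring fusion follows from the C5 and C10 centres set in step 2, since only the trans-diequatorial isopropenyl and chain can reach each other. The step needs chemoselective hydrogen atom transfer to the electron-rich 1,1-disubstituted alkene beside the conjugated enone alkene, and cyclization faster than reduction of the radical; the electron-poor enone is a poor partner for the metal hydride and cannot be reached by the C4 radical within the molecule, while the sulfonylhydrazone is a strong radical acceptor held six atoms away.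

**Step 6**
Reactants: 10 bicyclic enone
Product: 12 (4aS,8aS)-2,5,5,8a-tetramethyl-3,4,4a,5,6,7,8,8a-octahydronaphthalen-1-yl trifluoromethanesulfonate, via lithium enolate 11 (not isolated)
Conditions: LiBH(s-Bu)3, THF, −78 °C; then PhNTf2, −78 → 20 °C
Reagents that add atoms: N-phenylbis(trifluoromethanesulfonimide), O=S(=O)(N(c1ccccc1)S(=O)(=O)C(F)(F)F)C(F)(F)F
Why: Conjugate (1,4) hydride reduction of the β-unsubstituted, carbonyl-hindered enone gives the C8=C9 lithium enolate regiospecifically, and O-sulfonylation by PhNTf2 converts it into the enol triflate (reductive enolate triflation).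

**Step 7**
Reactants: 12 enol triflate
Product: 13 methyl (4aS,8aS)-2,5,5,8a-tetramethyl-3,4,4a,5,6,7,8,8a-octahydronaphthalene-1-carboxylate
Conditions: Pd(OAc)2, dppp, CO (1 atm), MeOH, Et3N, DMF, 70 °C
Reagents that add atoms: carbon monoxide, [C-]#[O+]; methanol, CO
Why: Palladium-catalysed methoxycarbonylation of the enol triflate (oxidative addition, CO insertion, methanolysis) installs C11 as the conjugated ester, as established for 2,6,6-trisubstituted cyclohexenyl triflates.

**Step 8**
Reactants: 13 conjugated ester
Product: 17 1-[(1S,4aS,8aS)-5,5,8a-trimethyl-2-methylidenedecahydronaphthalen-1-yl]ethan-1-one, via lithium ester dienolate 14 (not isolated), via vinylketene 15 (not isolated), via lithium ketone dienolate 16 (not isolated)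
Conditions: n-BuLi, THF, −78 → 0 °C; MeLi, 0 → 20 °C; then AcOH, THF, −78 °C
Reagents that add atoms: methyllithium, [Li]C
Why: γ-Deprotonation of the C17 methyl group syn to the ester gives the exocyclic dienolate, which on warming expels LiOMe to a hindered vinylketene that takes up exactly one MeLi (C12); kinetic α-protonation of the resulting dienolate at C9 from the α face, anti to the axial C10 methyl, sets the 9α-H centre and leaves the exocyclic C8=C17 alkene (ester-enolate to ketene tandem addition with deconjugative protonation, as used for damascone-type ketones).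

**Step 9**
Reactants: 17 methyl ketone
Product: 19 trimethylsilyl enol ether of 17 (C11=C12), via lithium enolate 18 (not isolated)
Conditions: LiN(i-Pr)2, THF, −78 °C; Me3SiCl, Et3N, −78 → 0 °C
Reagents that add atoms: chlorotrimethylsilane, C[Si](C)(C)Cl
Why: Kinetic deprotonation by the hindered amide base occurs at the methyl group (C12) and not at the shielded tertiary C9–H, and O-silylation gives the less substituted silyl enol ether (kinetic enolate trapping).

**Step 10**
Reactants: 20 α-bromo-γ-butyrolactone (racemic)
Product: 21 3-(phenylthio)dihydrofuran-2(3H)-one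
Conditions: PhSH, Et3N, CH2Cl2, 0 → 20 °C
Reagents that add atoms: thiophenol, Sc1ccccc1
Why: SN2 displacement of the activated α-bromide by thiophenolate gives the α-phenylthio lactone; the lactone ring is purchased intact and is never opened or closed.

**Step 11**
Reactants: 21 α-phenylthio lactone
Product: 22 3-chloro-3-(phenylthio)dihydrofuran-2(3H)-one
Conditions: N-chlorosuccinimide, CCl4, 20 °C (used crude)
Reagents that add atoms: N-chlorosuccinimide, O=C1CCC(=O)N1Cl
Why: α-Chlorination of the sulfide proceeds through the chlorosulfonium salt and the thionium ion (Pummerer-type) to the tertiary α-chloro sulfide.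

**Step 12**
Reactants: 19 silyl enol ether; 22 α-chloro sulfide
Product: 23 3-{2-oxo-2-[(1S,4aS,8aS)-5,5,8a-trimethyl-2-methylidenedecahydronaphthalen-1-yl]ethyl}-3-(phenylthio)dihydrofuran-2(3H)-one
Conditions: ZnBr2 (cat.), CH2Cl2, −20 → 0 °C
Reagents that add atoms: none
Why: ZnBr2 ionizes the α-chloro sulfide to a sulfur-stabilized carbocation that is captured by the silyl enol ether at C12 (Mukaiyama-type α-thioalkylation), forming the C12–C13 bond without base so that the epimerizable C9 centre and the β,γ-unsaturated ketone are untouched.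

**Step 13**
Reactants: 23 keto sulfide
Product: 25 (1R)-2-[2-oxo-3-(phenylthio)tetrahydrofuran-3-yl]-1-[(1S,4aS,8aS)-5,5,8a-trimethyl-2-methylidenedecahydronaphthalen-1-yl]ethyl acetate, via lithium alkoxide 24 (not isolated)
Conditions: LiBH(s-Bu)3, THF, −78 °C; then Ac2O, DMAP, −78 → 0 °C
Reagents that add atoms: acetic anhydride, CC(=O)OC(C)=O
Why: Felkin–Anh addition of the bulky hydride anti to the quaternary C10 substituent, with the C12 chain beside the small C9–H, should give the (11R)-alkoxide, which is acetylated in situ before it can exchange with the lactone carbonyl.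

**Step 14**
Reactants: 25 acetoxy sulfide
Product: 27 (1R)-2-(2-oxo-2,5-dihydrofuran-3-yl)-1-[(1S,4aS,8aS)-5,5,8a-trimethyl-2-methylidenedecahydronaphthalen-1-yl]ethyl acetate (CNP0182424.2), via sulfoxide 26 (not isolated)
Conditions: mCPBA (1 equiv), CH2Cl2, −78 °C; then toluene, CaCO3, 110 °C
Reagents that add atoms: none
Why: Chemoselective S-oxidation at low temperature followed by thermal syn-elimination of benzenesulfenic acid toward the ring methylene C14 gives the endocyclic α-substituted butenolide (sulfoxide elimination), the standard α-phenylthio lactone route to 3-alkylbutenolides; no ring is formed or broken.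

**Compound list**

1 | (R)-(−)-carvone, (5R)-2-methyl-5-(prop-1-en-2-yl)cyclohex-2-en-1-one | CC1=CC[C@@H](C(C)=C)CC1=O | starting material
2 | lithium cross-conjugated dienolate of 1 | CC1=CC[C@@H](C(C)=C)C=C1[O-].[Li+] | intermediate
3 | (5R)-2,6-dimethyl-5-(prop-1-en-2-yl)cyclohex-2-en-1-one (6-methylcarvone, both C6 epimers) | CC1=CC[C@@H](C(C)=C)C(C)C1=O | intermediate
4 | lithium enolate of 3 (tetrasubstituted) | CC1=CC[C@@H](C(C)=C)C(C)=C1[O-].[Li+] | intermediate
5 | (5S,6S)-2,6-dimethyl-5-(prop-1-en-2-yl)-6-(prop-2-yn-1-yl)cyclohex-2-en-1-one | CC1=CC[C@@H](C(C)=C)[C@](C)(CC#C)C1=O | intermediate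
6 | (E)-alkenylbis(3-methylbutan-2-yl)borane from 5 | CC1=CC[C@@H](C(C)=C)[C@](C)(C/C=C/B(C(C)C(C)C)C(C)C(C)C)C1=O | intermediate
7 | 3-[(1S,6S)-1,3-dimethyl-2-oxo-6-(prop-1-en-2-yl)cyclohex-3-en-1-yl]propanal | CC1=CC[C@@H](C(C)=C)[C@](C)(CCC=O)C1=O | intermediate
8 | N′-tosylhydrazone of 7 | CC1=CC[C@@H](C(C)=C)[C@](C)(CCC=NNS(=O)(=O)c2ccc(C)cc2)C1=O | intermediate
9 | cyclized N-alkyl-N′-tosylhydrazide (hydrazide on C3 of the trans-decalin enone, either C3 epimer) | CC1=CC[C@H]2C(C)(C)C(NNS(=O)(=O)c3ccc(C)cc3)CC[C@]2(C)C1=O | intermediate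
10 | (4aS,8aS)-2,5,5,8a-tetramethyl-4a,5,6,7,8,8a-hexahydronaphthalen-1(4H)-one | CC1=CC[C@H]2C(C)(C)CCC[C@]2(C)C1=O | intermediate
11 | lithium C8=C9 enolate from 10 | CC1=C([O-])[C@@]2(C)CCCC(C)(C)[C@@H]2CC1.[Li+] | intermediate
12 | (4aS,8aS)-2,5,5,8a-tetramethyl-3,4,4a,5,6,7,8,8a-octahydronaphthalen-1-yl trifluoromethanesulfonate | CC1=C(OS(=O)(=O)C(F)(F)F)[C@@]2(C)CCCC(C)(C)[C@@H]2CC1 | intermediate
13 | methyl (4aS,8aS)-2,5,5,8a-tetramethyl-3,4,4a,5,6,7,8,8a-octahydronaphthalene-1-carboxylate | CC1=C(C(=O)OC)[C@@]2(C)CCCC(C)(C)[C@@H]2CC1 | intermediate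
14 | lithium exocyclic ester dienolate of 13 | C=C1CC[C@H]2C(C)(C)CCC[C@]2(C)C1=C(OC)[O-].[Li+] | intermediate
15 | vinylketene from 14 | C=C1CC[C@H]2C(C)(C)CCC[C@]2(C)C1=C=O | intermediate
16 | lithium dienolate of methyl ketone 17 | C=C1CC[C@H]2C(C)(C)CCC[C@]2(C)C1=C(C)[O-].[Li+] | intermediate
17 | 1-[(1S,4aS,8aS)-5,5,8a-trimethyl-2-methylidenedecahydronaphthalen-1-yl]ethan-1-one | C=C1CC[C@H]2C(C)(C)CCC[C@]2(C)[C@H]1C(C)=O | intermediate
18 | kinetic lithium enolate of 17 (C11=C12) | C=C1CC[C@H]2C(C)(C)CCC[C@]2(C)[C@H]1C(=C)[O-].[Li+] | intermediate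
19 | trimethylsilyl enol ether of 17 (C11=C12) | C=C1CC[C@H]2C(C)(C)CCC[C@]2(C)[C@H]1C(=C)O[Si](C)(C)C | intermediate
20 | α-bromo-γ-butyrolactone, 3-bromodihydrofuran-2(3H)-one (racemic) | O=C1OCCC1Br | starting material
21 | 3-(phenylthio)dihydrofuran-2(3H)-one | O=C1OCCC1Sc1ccccc1 | intermediate
22 | 3-chloro-3-(phenylthio)dihydrofuran-2(3H)-one | O=C1OCCC1(Cl)Sc1ccccc1 | intermediate
23 | 3-{2-oxo-2-[(1S,4aS,8aS)-5,5,8a-trimethyl-2-methylidenedecahydronaphthalen-1-yl]ethyl}-3-(phenylthio)dihydrofuran-2(3H)-one | C=C1CC[C@H]2C(C)(C)CCC[C@]2(C)[C@H]1C(=O)CC1(Sc2ccccc2)CCOC1=O | intermediate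
24 | lithium (11R)-alkoxide from 23 | C=C1CC[C@H]2C(C)(C)CCC[C@]2(C)[C@H]1[C@@H](CC1(Sc2ccccc2)CCOC1=O)[O-].[Li+] | intermediate
25 | (1R)-2-[2-oxo-3-(phenylthio)tetrahydrofuran-3-yl]-1-[(1S,4aS,8aS)-5,5,8a-trimethyl-2-methylidenedecahydronaphthalen-1-yl]ethyl acetate | C=C1CC[C@H]2C(C)(C)CCC[C@]2(C)[C@H]1[C@@H](CC1(Sc2ccccc2)CCOC1=O)OC(C)=O | intermediate
26 | sulfoxide of 25 | C=C1CC[C@H]2C(C)(C)CCC[C@]2(C)[C@H]1[C@@H](CC1(S(=O)c2ccccc2)CCOC1=O)OC(C)=O | intermediate
27 | (1R)-2-(2-oxo-2,5-dihydrofuran-3-yl)-1-[(1S,4aS,8aS)-5,5,8a-trimethyl-2-methylidenedecahydronaphthalen-1-yl]ethyl acetate | C=C1CC[C@H]2C(C)(C)CCC[C@]2(C)[C@H]1[C@@H](CC1=CCOC1=O)OC(C)=O | target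

**Step count.** Total: 14 steps. Longest linear sequence: 12 steps (steps 1–9 and 12–14); the lactone branch is steps 10–11.

**Steps most likely to fail**

Step 5 (radical ring closure). The tertiary radical may be reduced before it cyclizes (net hydrogenation of the isopropenyl group), or the hydrazide may not lose sulfinate and nitrogen cleanly. The fallback sets out from aldehyde 7 and returns at enol triflate 12. Wittig methylenation of the aldehyde (Ph3P=CH2, THF, 0 °C) gives the butenyl dienone F1. Ring-closing metathesis with second-generation Grubbs catalyst, RuCl2(H2IMes)(PCy3)(=CHPh), joins the vinyl and isopropenyl groups and closes ring A as the 4-methylcyclohexene dienone F2. Simmons–Smith cyclopropanation (Et2Zn, CH2I2) of the electron-rich C3=C4 alkene gives the cyclopropane F3. Hydrogenolysis (H2, PtO2, AcOH) opens the cyclopropane at its least hindered bond to the gem-dimethyl group and saturates the enone alkene, giving the saturated decalone F4. LiN(i-Pr)2 then PhNTf2 gives 12, because C8–H is the only enolizable position.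

Step 8 (ketene tandem addition and deconjugative protonation). Elimination of methoxide to the ketene may be incomplete, the base may add to the ester, or the dienolate may be protonated at the γ-carbon and return the conjugated isomer. The fallback sets out from ester 13 and returns at methyl ketone 17. Photochemical deconjugation (254 nm, hexane, catalytic 1,2-dimethylimidazole) moves a hydrogen from the syn C17 methyl group through the photodienol and gives the β,γ-unsaturated ester F5. i-Bu2AlH at −78 °C gives the aldehyde F6, MeMgBr gives the carbinol F7, and Dess–Martin periodinane gives 17.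

Step 13 (reduction at C11). Facial selectivity at C11 may be poor, or the alkoxide may exchange with the lactone before it is acetylated. The fallback sets out from ketone 23 and returns at acetate 25. Catalyst-controlled Corey–Bakshi–Shibata reduction ((S)-2-methyl-CBS-oxazaborolidine, BH3·SMe2, −20 °C) gives the (11R)-alcohol F8, isolated under neutral conditions. Ac2O, pyridine and DMAP then give 25.

**Further compounds**

F1 | step 5 | (5S,6S)-6-(but-3-en-1-yl)-2,6-dimethyl-5-(prop-1-en-2-yl)cyclohex-2-en-1-one | CC1=CC[C@@H](C(C)=C)[C@](C)(CCC=C)C1=O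
F2 | step 5 | (4aS,8aS)-2,5,8a-trimethyl-4a,7,8,8a-tetrahydronaphthalen-1(4H)-one | CC1=CC[C@H]2C(C)=CCC[C@]2(C)C1=O
F3 | step 5 | cyclopropane on the C3=C4 bond of F2 (either face) | CC1=CC[C@H]2C3(C)CC3CC[C@]2(C)C1=O
F4 | step 5 | (4aS,8aS)-2,5,5,8a-tetramethyloctahydronaphthalen-1(2H)-one (C8 epimers) | CC1CC[C@H]2C(C)(C)CCC[C@]2(C)C1=O
F5 | step 8 | methyl (1S,4aS,8aS)-5,5,8a-trimethyl-2-methylidenedecahydronaphthalene-1-carboxylate | C=C1CC[C@H]2C(C)(C)CCC[C@]2(C)[C@H]1C(=O)OC
F6 | step 8 | (1S,4aS,8aS)-5,5,8a-trimethyl-2-methylidenedecahydronaphthalene-1-carbaldehyde | C=C1CC[C@H]2C(C)(C)CCC[C@]2(C)[C@H]1C=O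
F7 | step 8 | 1-[(1S,4aS,8aS)-5,5,8a-trimethyl-2-methylidenedecahydronaphthalen-1-yl]ethan-1-ol (carbinol epimers) | C=C1CC[C@H]2C(C)(C)CCC[C@]2(C)[C@H]1C(C)O
F8 | step 13 | 3-{(2R)-2-hydroxy-2-[(1S,4aS,8aS)-5,5,8a-trimethyl-2-methylidenedecahydronaphthalen-1-yl]ethyl}-3-(phenylthio)dihydrofuran-2(3H)-one | C=C1CC[C@H]2C(C)(C)CCC[C@]2(C)[C@H]1[C@@H](CC1(Sc2ccccc2)CCOC1=O)O
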